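**Retrosynthetic overview**
Target 16 comes from 4,5,6-tribromo-1H-indole 13 by two sulfenylations at C3, the second sulfur moving to C2; 13 comes from N-tosyl indoline 11 by dehydrogenation and removal of the sulfonyl group.
Indoline 11 comes from aryne 10 and two bromides (Li2CuBr4); 10 comes from triyne 9 by a thermal hexadehydro-Diels–Alder reaction that forms C3a–C7a and C6–C7 and closes the five-membered ring (N1, C2, C3, C3a, C7a) and the benzene ring in the same event.
The strategy rests on the unbroken run C4(Br)–C5(Br)–C6(Br) beside C7–H on the benzo ring: C3a, C4, C5, C6 (Br on C6) are the four carbons of a 1-bromo-1,3-diyne and C7a, C7 (H on C7) are the two carbons of a terminal ynamide, so the aryne bond falls on C4–C5, the two carbons still lacking bromine.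
Triyne 9 comes from N-ethynylation of bromodiyne sulfonamide 6 with alkynyliodonium salt 7; 6 comes from silicon/bromine exchange on 5, made by Cadiot–Chodkiewicz coupling of 3 (from 1 and 2) with 4.

Key step: step 5

Assumption: the bromodiynes 6 and 9 are taken to survive rapid chromatography and brief cold storage in solution in the dark; both are used at once.

Step 1
Reactants: 1 but-3-yn-1-amine hydrochloride; 2 4-methylbenzenesulfonyl chloride
Product: 3 N-(but-3-yn-1-yl)-4-methylbenzenesulfonamide
Conditions: Et3N (2.5 equiv), CH2Cl2, 0 °C to rt
Reagents that add atoms: none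
Why: Sulfonylation of a primary amine by a sulfonyl chloride is fast and selective at nitrogen, and the terminal alkyne is inert.

Step 2
Reactants: 3 N-(but-3-yn-1-yl)-4-methylbenzenesulfonamide; 4 (bromoethynyl)tri(propan-2-yl)silane
Product: 5 4-methyl-N-{6-[tri(propan-2-yl)silyl]hexa-3,5-diyn-1-yl}benzenesulfonamide
Conditions: CuCl (5 mol %), NH2OH·HCl, 30% aq. n-BuNH2, CH2Cl2, 0 °C to rt
Reagents that add atoms: none
Why: In this Cadiot–Chodkiewicz coupling the copper acetylide of 3 (monovalent copper, kept reduced by hydroxylamine) should couple with bromoalkyne 4 to the unsymmetrical diyne, the bulky silyl group holding back homocoupling and the sulfonamide N–H staying untouched at this temperature.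

Step 3
Reactants: 5 4-methyl-N-{6-[tri(propan-2-yl)silyl]hexa-3,5-diyn-1-yl}benzenesulfonamide
Product: 6 N-(6-bromohexa-3,5-diyn-1-yl)-4-methylbenzenesulfonamide
Conditions: AgF (1.2 equiv), NBS (1.2 equiv), MeCN, rt, dark
Reagents that add atoms: N-bromosuccinimide, O=C1CCC(=O)N1Br
Why: In this desilylative bromination fluoride from AgF cleaves the C(sp)–Si bond to a silver acetylide that NBS brominates at once, a known one-flask exchange for bulky silyl alkynes and diynes; acetonitrile binds the silver ion and should keep it from cyclising the N–H onto the diyne.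

Step 4
Reactants: 6 N-(6-bromohexa-3,5-diyn-1-yl)-4-methylbenzenesulfonamide; 7 phenyl[(trimethylsilyl)ethynyl]iodonium trifluoromethanesulfonate
Product: 9 N-(6-bromohexa-3,5-diyn-1-yl)-N-ethynyl-4-methylbenzenesulfonamide, via N-[(trimethylsilyl)ethynyl] sulfonamide 8 (not isolated)
Conditions: Cs2CO3 (1.3 equiv), DMF, 0 °C; then 7 (1.2 equiv), 0 °C to rt, short reaction time; aqueous work-up
Reagents that add atoms: none
Why: In this N-alkynylation of a sulfonamide anion by an alkynyliodonium salt, nitrogen adds to the β-carbon, iodobenzene leaves to give an alkylidene carbene and a 1,2-silyl shift gives silyl ynamide 8, whose C–Si bond is then cleaved by carbonate and adventitious water in DMF to leave the terminal ynamide; cold, short conditions should spare the bromodiyne.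

Step 5
Reactants: 9 N-(6-bromohexa-3,5-diyn-1-yl)-N-ethynyl-4-methylbenzenesulfonamide
Product: 11 4,5,6-tribromo-1-(4-methylbenzenesulfonyl)-2,3-dihydro-1H-indole, via 6-bromo-1-tosylindoline-4,5-aryne 10 (not isolated)
Conditions: Li2CuBr4 (stock solution in THF, 6 equiv), THF, 0.01 M in 9, sealed tube, 100 °C, dark
Reagents that add atoms: dilithium tetrabromocuprate, [Li+].[Li+].[Cu+2].[Br-].[Br-].[Br-].[Br-]
Why: Proposed new method: heating should bring the 1,3-diyne (four carbons) and the ynamide (two carbons) of 9 together in an intramolecular hexadehydro-Diels–Alder reaction, probably stepwise through a diradical formed by the C3a–C7a bond and closed by the C6–C7 bond, to give aryne 10 with its strained bond between C4 and C5; Li2CuBr4 then delivers bromide to one aryne carbon and a second equivalent of divalent copper turns the aryl–copper bond into the second C–Br bond, leaving CuBr. The closest known reaction types are the thermal hexadehydro-Diels–Alder cyclisation of ynamide-linked triynes to indoline arynes and the 1,2-dichlorination of such arynes with Li2CuCl4; the bromoalkyne terminus and the change from chloride to bromide are the untested parts. The five-membered ring closes through the C3a–C7a bond with both alkynes exocyclic to it (exo-dig at either end), and the benzene ring closes through the C6–C7 bond as the second bond of the [4+2] process. No stereocenter is formed. The step needs a single mode of ring fusion, which the three-atom tether C3–C2–N1 enforces because only the tether-bearing diyne carbon can reach the nitrogen-bearing ynamide carbon, and it needs capture of 10 by bromide ahead of hydrogen transfer from THF or attack by a second triyne, which excess cuprate and high dilution of 9 should secure; since both aryne carbons receive bromine, the sense of addition does not matter.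

Step 6
Reactants: 11 4,5,6-tribromo-1-(4-methylbenzenesulfonyl)-2,3-dihydro-1H-indole
Product: 12 4,5,6-tribromo-1-(4-methylbenzenesulfonyl)-1H-indole
Conditions: DDQ (3 equiv), PhCl, reflux
Reagents that add atoms: none
Why: DDQ dehydrogenation of an indoline, by hydride abstraction at C3 or C2 and loss of a proton, aromatises the five-membered ring; the conversion is known for N-sulfonyl indolines and needs heat here because the arene is electron-poor, while the aryl bromides are inert.

Step 7
Reactants: 12 4,5,6-tribromo-1-(4-methylbenzenesulfonyl)-1H-indole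
Product: 13 4,5,6-tribromo-1H-indole
Conditions: Cs2CO3 (3 equiv), THF/MeOH 2:1, rt to 50 °C
Reagents that add atoms: none
Why: In this methanolysis of an N-sulfonyl indole, methoxide attacks sulfur and expels the indolide, a leaving group made better by three bromines, and the aryl bromides should not undergo substitution under such mild conditions.

Step 8
Reactants: 13 4,5,6-tribromo-1H-indole
Product: 16 4,5,6-tribromo-2,3-bis(methylsulfanyl)-1H-indole, via 4,5,6-tribromo-3-(methylsulfanyl)-1H-indole 14 (not isolated), via 4,5,6-tribromo-3,3-bis(methylsulfanyl)-3H-indole 15 (not isolated)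
Conditions: MeSCl (2.3 equiv, from MeSSMe and SO2Cl2, CH2Cl2, −20 °C), CH2Cl2, 0 °C to rt; aq. NaHCO3 work-up
Reagents that add atoms: methanesulfenyl chloride, CSCl
Why: In this electrophilic sulfenylation of indole the first MeSCl attacks C3 to give 14, the second attacks C3 again to give the 3,3-bis(sulfide) 15 (as its indoleninium salt), and a 1,2-shift of one sulfur to C2 through an episulfonium ion with loss of a proton gives the 2,3-bis(sulfide), the known course of double sulfenylation of indoles with sulfenyl chlorides.

**Compound list**
1 | but-3-yn-1-amine hydrochloride | C#CCCN.Cl | starting material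
2 | 4-methylbenzenesulfonyl chloride | Cc1ccc(cc1)S(Cl)(=O)=O | starting material
3 | N-(but-3-yn-1-yl)-4-methylbenzenesulfonamide | C#CCCNS(=O)(=O)c1ccc(C)cc1 | intermediate
4 | (bromoethynyl)tri(propan-2-yl)silane | CC(C)[Si](C#CBr)(C(C)C)C(C)C | starting material
5 | 4-methyl-N-{6-[tri(propan-2-yl)silyl]hexa-3,5-diyn-1-yl}benzenesulfonamide | Cc1ccc(cc1)S(=O)(=O)NCCC#CC#C[Si](C(C)C)(C(C)C)C(C)C | intermediate
6 | N-(6-bromohexa-3,5-diyn-1-yl)-4-methylbenzenesulfonamide | Cc1ccc(cc1)S(=O)(=O)NCCC#CC#CBr | intermediate
7 | phenyl[(trimethylsilyl)ethynyl]iodonium trifluoromethanesulfonate | C[Si](C)(C)C#C[I+]c1ccccc1.[O-]S(=O)(=O)C(F)(F)F | starting material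
8 | N-(6-bromohexa-3,5-diyn-1-yl)-4-methyl-N-[(trimethylsilyl)ethynyl]benzenesulfonamide | Cc1ccc(cc1)S(=O)(=O)N(CCC#CC#CBr)C#C[Si](C)(C)C | intermediate
9 | N-(6-bromohexa-3,5-diyn-1-yl)-N-ethynyl-4-methylbenzenesulfonamide | C#CN(CCC#CC#CBr)S(=O)(=O)c1ccc(C)cc1 | intermediate
10 | 6-bromo-1-(4-methylbenzenesulfonyl)-4,5-didehydro-2,3-dihydro-1H-indole (aryne) | Cc1ccc(cc1)S(=O)(=O)N1CCC2=C1C=C(Br)C#C2 | intermediate
11 | 4,5,6-tribromo-1-(4-methylbenzenesulfonyl)-2,3-dihydro-1H-indole | Cc1ccc(cc1)S(=O)(=O)N1CCc2c1cc(Br)c(Br)c2Br | intermediate
12 | 4,5,6-tribromo-1-(4-methylbenzenesulfonyl)-1H-indole | Cc1ccc(cc1)S(=O)(=O)n1ccc2c1cc(Br)c(Br)c2Br | intermediate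
13 | 4,5,6-tribromo-1H-indole | Brc1cc2[nH]ccc2c(Br)c1Br | intermediate
14 | 4,5,6-tribromo-3-(methylsulfanyl)-1H-indole | CSc1c[nH]c2cc(Br)c(Br)c(Br)c12 | intermediate
15 | 4,5,6-tribromo-3,3-bis(methylsulfanyl)-3H-indole | CSC1(SC)C=Nc2cc(Br)c(Br)c(Br)c21 | intermediate
16 | 4,5,6-tribromo-2,3-bis(methylsulfanyl)-1H-indole | CSc1[nH]c2cc(Br)c(Br)c(Br)c2c1SC | target

**Step count**
Total step count: 8. Longest linear sequence: 8 steps (1 to 16).

**Steps most likely to fail**

Step 5 (key step). What may go wrong: electrophilic bromination or oligomerisation of the terminal ynamide and the bromodiyne by the copper bromide reagent before cycloaromatisation, thermal decay of the bromodiyne, or quenching of aryne 10 by hydrogen transfer from THF instead of by bromide. The fallback uses known chemistry only and gives up the aryne. It does not set out from a numbered compound, because no compound before step 5 carries the arene; it sets out from commercial 3,4,5-tribromoaniline F1 and comes back to the route at indole 13. Iodination of 3,4,5-tribromoaniline F1 with ICl in AcOH goes ortho to nitrogen (para is blocked) and should give 3,4,5-tribromo-2-iodoaniline F2. Sonogashira coupling with ethynyltrimethylsilane (PdCl2(PPh3)2, CuI, Et3N, rt) should take place at the C–I bond only and give 3,4,5-tribromo-2-[(trimethylsilyl)ethynyl]aniline F3. K2CO3 in MeOH removes silicon to give 3,4,5-tribromo-2-ethynylaniline F4, and CuI in DMF at 100 °C closes the pyrrole ring by 5-endo-dig hydroamination to 13, which enters step 8.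

Step 6. What may go wrong: hydride abstraction by DDQ is too slow on an N-sulfonyl indoline that carries three bromines, so that 11 is recovered or degrades on long heating. The fallback sets out from indoline 11 and comes back at indole 13, bypassing 12; it reverses the order of the two operations. TfOH in 1,2-dichloroethane at 90 °C cleaves the N-aryl sulfonamide (acid hydrolysis, favoured by the electron-poor arene) and should give 4,5,6-tribromo-2,3-dihydro-1H-indole F5. MnO2 in CH2Cl2 at rt then dehydrogenates the free indoline, whose nitrogen lone pair now assists, to 13.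

Step 4. What may go wrong: the sulfonamide anion or carbonate adds to the bromodiyne in DMF, or the free ynamide oligomerises under base once silicon is lost. The fallback sets out from sulfonamide 6 and comes back at indoline 11; it keeps silicon on the ynamide through the cycloaromatisation. Deprotonation of 6 with KN(SiMe3)2 in toluene at 0 °C and addition of 7 should give silyl ynamide 8, now isolated (no carbonate, no polar solvent). Heating 8 with Li2CuBr4 as in step 5 should give, via 6-bromo-1-(4-methylbenzenesulfonyl)-7-(trimethylsilyl)-4,5-didehydro-2,3-dihydro-1H-indole F6, 4,5,6-tribromo-1-(4-methylbenzenesulfonyl)-7-(trimethylsilyl)-2,3-dihydro-1H-indole F7; the copper reagent then meets no terminal alkyne. TfOH (1 equiv) in CH2Cl2 at 0 °C should remove silicon by ipso-protodesilylation at C7, helped by relief of strain between the N-sulfonyl group and the C6 bromine, to give 11.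

**Further compounds**
F1 | step 5 | 3,4,5-tribromoaniline | Nc1cc(Br)c(Br)c(Br)c1
F2 | step 5 | 3,4,5-tribromo-2-iodoaniline | Nc1cc(Br)c(Br)c(Br)c1I
F3 | step 5 | 3,4,5-tribromo-2-[(trimethylsilyl)ethynyl]aniline | C[Si](C)(C)C#Cc1c(N)cc(Br)c(Br)c1Br
F4 | step 5 | 3,4,5-tribromo-2-ethynylaniline | C#Cc1c(N)cc(Br)c(Br)c1Br
F5 | step 6 | 4,5,6-tribromo-2,3-dihydro-1H-indole | Brc1cc2NCCc2c(Br)c1Br
F6 | step 4 | 6-bromo-1-(4-methylbenzenesulfonyl)-7-(trimethylsilyl)-4,5-didehydro-2,3-dihydro-1H-indole (aryne) | Cc1ccc(cc1)S(=O)(=O)N1CCC2=C1C([Si](C)(C)C)=C(Br)C#C2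
F7 | step 4 | 4,5,6-tribromo-1-(4-methylbenzenesulfonyl)-7-(trimethylsilyl)-2,3-dihydro-1H-indole | Cc1ccc(cc1)S(=O)(=O)N1CCc2c1c([Si](C)(C)C)c(Br)c(Br)c2Br
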